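**Retrosynthetic overview**
1. The C3 angelate and C6 acetate go on last; the oxirane comes from a hydroxyl-directed, peripheral epoxidation of a germacra-1(10),4-dien-6-ol.
2. The ten-membered carbocycle is closed at C6–C7 by a new chromium-catalysed, ligand-controlled enantioselective macrocyclising allylation of an acyclic 12-chloro-4-silyloxy-farnesal (sets C6 and C7).
3. The acyclic chain comes from geranyl chloride and ethyl (E)-3-methyl-4-oxobut-2-enoate (α-selective allylbarium addition); oxidation and CBS reduction set C3; SeO2 oxidation and chlorination functionalise the terminus.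
4. Ring order: ten-membered carbocycle first (step 9), oxirane second (step 10).

Assumption: ring compounds carry germacrane locants (C1=C10 alkene, C3 angeloyloxy, C4/C5 oxirane carbons with the methyl on C4, C6 acetoxy, C7 isopropyl); acyclic compounds carry IUPAC chain locants.

**Step 1**
Reactants: 1 geranyl chloride; 2 ethyl (2E)-3-methyl-4-oxobut-2-enoate
Product: 4 ethyl (2E,6E)-4-hydroxy-3,7,11-trimethyldodeca-2,6,10-trienoate (racemic at C4), via geranylbarium chloride 3 (not isolated)
Conditions: BaI2, lithium biphenylide (LiC12H10, 2 equiv), THF, rt; 1, −78 °C; then 2, −78 °C; H2O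
Reagents that add atoms: barium diiodide, [Ba+2].[I-].[I-] (source of the barium in 3; no reagent atoms other than hydrogen remain in 4)
Why: Allylbarium addition (Yamamoto type): 3 attacks the aldehyde of 2 through its α-carbon with retention of the E alkene, giving the linear homoallylic alcohol instead of the γ-adduct, and the aldehyde reacts far faster than the conjugated ester at −78 °C; the new carbinol is racemic here.

**Step 2**
Reactants: 4 ethyl (2E,6E)-4-hydroxy-3,7,11-trimethyldodeca-2,6,10-trienoate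
Product: 5 ethyl (2E,6E)-3,7,11-trimethyl-4-oxododeca-2,6,10-trienoate
Conditions: Dess–Martin periodinane, pyridine, CH2Cl2, 0 °C
Reagents that add atoms: none
Why: Dess–Martin oxidation under buffered, non-basic conditions gives the ketone without moving the β,γ-alkene into conjugation and erases the racemic centre.

**Step 3**
Reactants: 5 ethyl (2E,6E)-3,7,11-trimethyl-4-oxododeca-2,6,10-trienoate
Product: 6 ethyl (2E,4S,6E)-4-hydroxy-3,7,11-trimethyldodeca-2,6,10-trienoate
Conditions: (R)-2-methyl-CBS-oxazaborolidine (20 mol%), catecholborane (1.5 equiv), toluene, −78 °C; MeOH, then aqueous work-up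
Reagents that add atoms: none
Why: Corey–Bakshi–Shibata reduction: the α-methyl alkenyl side is the large group and the allylic CH2 side the small one, so the (R)-catalyst delivers hydride to give the (S)-carbinol (future C3), while catecholborane at −78 °C leaves ester and alkenes alone.

**Step 4**
Reactants: 6 ethyl (2E,4S,6E)-4-hydroxy-3,7,11-trimethyldodeca-2,6,10-trienoate
Product: 7 ethyl (2E,4S,6E)-4-[(tert-butyldimethylsilyl)oxy]-3,7,11-trimethyldodeca-2,6,10-trienoate
Conditions: TBSCl, imidazole, DMF, rt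
Reagents that add atoms: tert-butyldimethylsilyl chloride, CC(C)(C)[Si](C)(C)Cl
Why: Standard silylation of the secondary alcohol gives an ether that survives the hydride, chromium and vanadium steps and keeps the C3 oxygen from directing the later epoxidation.

**Step 5**
Reactants: 7 ethyl (2E,4S,6E)-4-[(tert-butyldimethylsilyl)oxy]-3,7,11-trimethyldodeca-2,6,10-trienoate
Product: 8 ethyl (2E,4S,6E,10E)-4-[(tert-butyldimethylsilyl)oxy]-12-hydroxy-3,7,11-trimethyldodeca-2,6,10-trienoate
Conditions: SeO2 (0.2 equiv), t-BuOOH (2 equiv), salicylic acid (0.1 equiv), CH2Cl2, 0 °C → rt; stop at partial conversion and recycle 7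
Reagents that add atoms: tert-butyl hydroperoxide, CC(C)(C)OO (oxygen source, relayed by catalytic SeO2)
Why: Sharpless SeO2/t-BuOOH allylic oxidation (ene reaction then [2,3]-shift) selects the E-methyl of the terminal, most electron-rich trisubstituted alkene, as is usual for geranyl and farnesyl esters, and the enoate alkene is deactivated.

**Step 6**
Reactants: 8 ethyl (2E,4S,6E,10E)-4-[(tert-butyldimethylsilyl)oxy]-12-hydroxy-3,7,11-trimethyldodeca-2,6,10-trienoate
Product: 10 ethyl (2E,4S,6E,10E)-4-[(tert-butyldimethylsilyl)oxy]-12-chloro-3,7,11-trimethyldodeca-2,6,10-trienoate, via allylic mesylate 9 (not isolated)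
Conditions: MsCl, 2,4,6-collidine, LiCl, DMF, 0 °C
Reagents that add atoms: methanesulfonyl chloride, CS(=O)(=O)Cl (mesyl group of 9); lithium chloride, [Li+].[Cl-] (chlorine of 10)
Why: Mesylation and in situ SN2 displacement by chloride (Collington–Meyers conditions) convert the primary allylic alcohol to the chloride without allylic transposition or loss of E geometry.

**Step 7**
Reactants: 10 ethyl (2E,4S,6E,10E)-4-[(tert-butyldimethylsilyl)oxy]-12-chloro-3,7,11-trimethyldodeca-2,6,10-trienoate
Product: 11 (2E,4S,6E,10E)-4-[(tert-butyldimethylsilyl)oxy]-12-chloro-3,7,11-trimethyldodeca-2,6,10-trien-1-ol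
Conditions: iBu2AlH (2.5 equiv), CH2Cl2, −78 °C; aq. potassium sodium tartrate
Reagents that add atoms: none
Why: DIBAL 1,2-reduction of the unsaturated ester gives the E allylic alcohol at −78 °C, where the allylic chloride and the silyl ether are inert.

**Step 8**
Reactants: 11 (2E,4S,6E,10E)-4-[(tert-butyldimethylsilyl)oxy]-12-chloro-3,7,11-trimethyldodeca-2,6,10-trien-1-ol
Product: 12 (2E,4S,6E,10E)-4-[(tert-butyldimethylsilyl)oxy]-12-chloro-3,7,11-trimethyldodeca-2,6,10-trienal
Conditions: MnO2 (15 equiv), CH2Cl2, rt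
Reagents that add atoms: none
Why: MnO2 oxidises only the allylic alcohol, under neutral conditions, to the E enal and does not touch the allylic chloride.

**Step 9**
Reactants: 12 (2E,4S,6E,10E)-4-[(tert-butyldimethylsilyl)oxy]-12-chloro-3,7,11-trimethyldodeca-2,6,10-trienal
Product: 15 (1(10)E,4E,3S,6R,7S)-3-[(tert-butyldimethylsilyl)oxy]germacra-1(10),4,11-trien-6-ol, via allylchromium dichloride 13 (not isolated), via trimethylsilyl ether 14 (not isolated)
Conditions: CrCl2 (10 mol%), ligand L = (S,S)-3,6-diphenyl-1,8-bis(4-isopropyl-4,5-dihydrooxazol-2-yl)-9H-carbazole (12 mol%), Mn powder (3 equiv), Me3SiCl (2 equiv), iPr2NEt (0.3 equiv), THF, rt, 12 added over 24 h by syringe pump (final 0.002 M); then K2CO3 (cat.), MeOH, 0 °C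
Reagents that add atoms: CrCl2, [Cr+2].[Cl-].[Cl-] (metal of 13); chlorotrimethylsilane, C[Si](C)(C)Cl (silyl group of 14); no reagent atoms other than hydrogen remain in 15
Why: Proposed new method: a chromium-catalysed, ligand-controlled enantioselective macrocyclising allylation, in which divalent chromium (regenerated by Mn and Me3SiCl) inserts into the allylic C–Cl bond to give the trivalent σ-allylchromium 13, which settles as the E primary allyl species and adds through its γ-carbon (C7) to the tethered s-trans enal in a closed chair Zimmerman–Traxler transition state with both ring tethers equatorial, so the C6–C7 bond closes the ten-membered ring with 6,7-anti stereochemistry while the tridentate carbazole bis(oxazoline) ligand blocks one enal face and, helped by the C3 silyloxy group preferring the outer face of the forming ring, fixes the absolute configuration; the closest known chemistry is the intermolecular chromium-catalysed asymmetric allylation and crotylation of aldehydes with this ligand class together with stoichiometric, non-asymmetric chromium or palladium/zinc allylative closures of ten-membered germacrane rings.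

**Step 10**
Reactants: 15 (1(10)E,4E,3S,6R,7S)-3-[(tert-butyldimethylsilyl)oxy]germacra-1(10),4,11-trien-6-ol
Product: 16 (1(10)E,3S,4S,5R,6S,7S)-3-[(tert-butyldimethylsilyl)oxy]-4,5-epoxygermacra-1(10),11-dien-6-ol
Conditions: VO(acac)2 (5 mol%), t-BuOOH (1.2 equiv, in decane), 2,6-lutidine (0.2 equiv), CH2Cl2, −20 → 0 °C
Reagents that add atoms: tert-butyl hydroperoxide, CC(C)(C)OO
Why: Hydroxyl-directed vanadium-catalysed epoxidation: only C4=C5 is allylic to the free C6–OH, and because ring carbons C2 and C7 lie on the inner face while allylic strain with the C4 methyl holds H6 in the alkene plane, the C6–OH (and the C3–OSi) sit on the outer face and oxygen is delivered there, giving the oxirane threo to both carbinol oxygens, which is the target configuration at C4 and C5.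

**Step 11**
Reactants: 16 (1(10)E,3S,4S,5R,6S,7S)-3-[(tert-butyldimethylsilyl)oxy]-4,5-epoxygermacra-1(10),11-dien-6-ol
Product: 17 (1(10)E,3S,4S,5R,6S,7S)-3-[(tert-butyldimethylsilyl)oxy]-4,5-epoxygermacr-1(10)-en-6-ol
Conditions: H2 (1 atm), RhCl(PPh3)3 (10 mol%), benzene, rt
Reagents that add atoms: none
Why: Homogeneous hydrogenation with RhCl(PPh3)3 reduces the unhindered 1,1-disubstituted isopropenyl alkene and leaves the trisubstituted ring alkene and the oxirane untouched; no stereocentre is created.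

**Step 12**
Reactants: 17 (1(10)E,3S,4S,5R,6S,7S)-3-[(tert-butyldimethylsilyl)oxy]-4,5-epoxygermacr-1(10)-en-6-ol
Product: 18 (1(10)E,3S,4S,5R,6S,7S)-3-[(tert-butyldimethylsilyl)oxy]-4,5-epoxygermacr-1(10)-en-6-yl acetate
Conditions: Ac2O, DMAP (0.2 equiv), pyridine, CH2Cl2, 0 °C → rt
Reagents that add atoms: acetic anhydride, CC(=O)OC(C)=O
Why: DMAP-catalysed acylation of the only free hydroxyl (C6) under basic conditions that do not open the oxirane or trigger transannular cyclisation.

**Step 13**
Reactants: 18 (1(10)E,3S,4S,5R,6S,7S)-3-[(tert-butyldimethylsilyl)oxy]-4,5-epoxygermacr-1(10)-en-6-yl acetate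
Product: 19 (1(10)E,3S,4R,5R,6S,7S)-6-acetoxy-4,5-epoxygermacr-1(10)-en-3-ol
Conditions: Bu4NF (2 equiv), AcOH (2 equiv), THF, 0 °C → rt
Reagents that add atoms: none
Why: Fluoride-mediated desilylation, buffered with acetic acid so that no free alkoxide can start a Payne rearrangement or acetate migration.

**Step 14**
Reactants: 19 (1(10)E,3S,4R,5R,6S,7S)-6-acetoxy-4,5-epoxygermacr-1(10)-en-3-ol
Product: 20 (1(10)E,3S,4R,5R,6S,7S)-6-acetoxy-4,5-epoxygermacr-1(10)-en-3-yl (Z)-2-methylbut-2-enoate (target, CNP0180504.4)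
Conditions: angelic acid (4 equiv), 2,4,6-trichlorobenzoyl chloride (4 equiv), Et3N (8 equiv), toluene, rt, 2 h, filter; then 19, toluene, 75 °C
Reagents that add atoms: angelic acid [(Z)-2-methylbut-2-enoic acid], C/C=C(/C)C(=O)O
Why: Yamaguchi-type mixed-anhydride esterification run without DMAP, the established way to acylate hindered secondary alcohols with angelic acid without isomerisation to the tiglate, under amine-buffered conditions that spare the acid-labile epoxy-alkene.

**Compound list**
(The descriptor at C6 in 14 and 15 and at C4 in 16–18 differs from the target only because CIP ranking changes; the spatial arrangement is the same throughout.)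

1 | geranyl chloride [(2E)-1-chloro-3,7-dimethylocta-2,6-diene] | ClC/C=C(\C)CCC=C(C)C | starting material
2 | ethyl (2E)-3-methyl-4-oxobut-2-enoate | CCOC(=O)/C=C(\C)C=O | starting material
3 | geranylbarium chloride | Cl[Ba]C/C=C(\C)CCC=C(C)C | intermediate (not isolated)
4 | ethyl (2E,6E)-4-hydroxy-3,7,11-trimethyldodeca-2,6,10-trienoate, racemic | CCOC(=O)/C=C(\C)C(O)C/C=C(\C)CCC=C(C)C | intermediate
5 | ethyl (2E,6E)-3,7,11-trimethyl-4-oxododeca-2,6,10-trienoate | CCOC(=O)/C=C(\C)C(=O)C/C=C(\C)CCC=C(C)C | intermediate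
6 | ethyl (2E,4S,6E)-4-hydroxy-3,7,11-trimethyldodeca-2,6,10-trienoate | CCOC(=O)/C=C(\C)[C@@H](O)C/C=C(\C)CCC=C(C)C | intermediate
7 | ethyl (2E,4S,6E)-4-[(tert-butyldimethylsilyl)oxy]-3,7,11-trimethyldodeca-2,6,10-trienoate | CCOC(=O)/C=C(\C)[C@@H](O[Si](C)(C)C(C)(C)C)C/C=C(\C)CCC=C(C)C | intermediate
8 | ethyl (2E,4S,6E,10E)-4-[(tert-butyldimethylsilyl)oxy]-12-hydroxy-3,7,11-trimethyldodeca-2,6,10-trienoate | CCOC(=O)/C=C(\C)[C@@H](O[Si](C)(C)C(C)(C)C)C/C=C(\C)CC/C=C(\C)CO | intermediate
9 | ethyl (2E,4S,6E,10E)-4-[(tert-butyldimethylsilyl)oxy]-12-(methanesulfonyloxy)-3,7,11-trimethyldodeca-2,6,10-trienoate | CCOC(=O)/C=C(\C)[C@@H](O[Si](C)(C)C(C)(C)C)C/C=C(\C)CC/C=C(\C)COS(C)(=O)=O | intermediate (not isolated)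
10 | ethyl (2E,4S,6E,10E)-4-[(tert-butyldimethylsilyl)oxy]-12-chloro-3,7,11-trimethyldodeca-2,6,10-trienoate | CCOC(=O)/C=C(\C)[C@@H](O[Si](C)(C)C(C)(C)C)C/C=C(\C)CC/C=C(\C)CCl | intermediate
11 | (2E,4S,6E,10E)-4-[(tert-butyldimethylsilyl)oxy]-12-chloro-3,7,11-trimethyldodeca-2,6,10-trien-1-ol | OC/C=C(\C)[C@@H](O[Si](C)(C)C(C)(C)C)C/C=C(\C)CC/C=C(\C)CCl | intermediate
12 | (2E,4S,6E,10E)-4-[(tert-butyldimethylsilyl)oxy]-12-chloro-3,7,11-trimethyldodeca-2,6,10-trienal | O=C/C=C(\C)[C@@H](O[Si](C)(C)C(C)(C)C)C/C=C(\C)CC/C=C(\C)CCl | intermediate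
13 | σ-allylchromium dichloride derived from 12 (C12–Cr bond, trivalent chromium, chiral ligand on the metal not drawn) | O=C/C=C(\C)[C@@H](O[Si](C)(C)C(C)(C)C)C/C=C(\C)CC/C=C(\C)C[Cr](Cl)Cl | intermediate (not isolated)
14 | (1(10)E,4E,3S,6R,7S)-3-[(tert-butyldimethylsilyl)oxy]-6-[(trimethylsilyl)oxy]germacra-1(10),4,11-triene | CC(C)(C)[Si](C)(C)O[C@H]1C/C=C(\C)CC[C@@H](C(C)=C)[C@H](O[Si](C)(C)C)/C=C1\C | intermediate (not isolated)
15 | (1(10)E,4E,3S,6R,7S)-3-[(tert-butyldimethylsilyl)oxy]germacra-1(10),4,11-trien-6-ol | CC(C)(C)[Si](C)(C)O[C@H]1C/C=C(\C)CC[C@@H](C(C)=C)[C@H](O)/C=C1\C | intermediate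
16 | (1(10)E,3S,4S,5R,6S,7S)-3-[(tert-butyldimethylsilyl)oxy]-4,5-epoxygermacra-1(10),11-dien-6-ol | CC(C)(C)[Si](C)(C)O[C@H]1C/C=C(\C)CC[C@@H](C(C)=C)[C@H](O)[C@H]2O[C@]12C | intermediate
17 | (1(10)E,3S,4S,5R,6S,7S)-3-[(tert-butyldimethylsilyl)oxy]-4,5-epoxygermacr-1(10)-en-6-ol | CC(C)(C)[Si](C)(C)O[C@H]1C/C=C(\C)CC[C@@H](C(C)C)[C@H](O)[C@H]2O[C@]12C | intermediate
18 | (1(10)E,3S,4S,5R,6S,7S)-3-[(tert-butyldimethylsilyl)oxy]-4,5-epoxygermacr-1(10)-en-6-yl acetate | CC(C)(C)[Si](C)(C)O[C@H]1C/C=C(\C)CC[C@@H](C(C)C)[C@H](OC(C)=O)[C@H]2O[C@]12C | intermediate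
19 | (1(10)E,3S,4R,5R,6S,7S)-6-acetoxy-4,5-epoxygermacr-1(10)-en-3-ol | O[C@H]1C/C=C(\C)CC[C@@H](C(C)C)[C@H](OC(C)=O)[C@H]2O[C@]12C | intermediate
20 | (1(10)E,3S,4R,5R,6S,7S)-6-acetoxy-4,5-epoxygermacr-1(10)-en-3-yl (Z)-2-methylbut-2-enoate | C/C=C(/C)C(=O)O[C@H]1C/C=C(\C)CC[C@@H](C(C)C)[C@H](OC(C)=O)[C@H]2O[C@]12C | target

**Total step count:** 14. **Longest linear sequence:** 14 steps (1 and 2 → 20; the route is fully linear).

**Three steps most likely to fail**

Step 9 (the proposed new macrocyclisation). The risks are oligomerisation, chromium-mediated pinacol coupling of the enal, low enantioselectivity, and a ligand sense that opposes the preference of the C3 centre; the sense of induction must be checked on the first run, and the (R,R)-ligand is equally available.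

Step 1 (allylbarium addition, with the sensitive ketone of step 2 behind it). The risks are the quality of the activated barium, the α/γ ratio, and isomerisation of the β,γ-unsaturated ketone 5 before reduction. The fallback sets out from 1 and comes back at 6, bypassing steps 1–3. (R)-4-Benzyloxazolidin-2-one is N-acylated (n-BuLi, THF, −78 °C; (4-methoxybenzyloxy)acetyl chloride) to (R)-4-benzyl-3-{[(4-methoxybenzyl)oxy]acetyl}oxazolidin-2-one F1. Its sodium enolate (NaN(SiMe3)2, THF, −78 °C) is alkylated with 1 in the presence of NaI (−78 → −40 °C), anti to the benzyl group (Evans glycolate alkylation), to give (R)-4-benzyl-3-[(2S,4E)-2-[(4-methoxybenzyl)oxy]-5,9-dimethyldeca-4,8-dienoyl]oxazolidin-2-one F2. Transamidation (MeONHMe·HCl, AlMe3, CH2Cl2) gives (2S,4E)-N-methoxy-2-[(4-methoxybenzyl)oxy]-N,5,9-trimethyldeca-4,8-dienamide F3. MeMgBr (THF, 0 °C) gives (3S,5E)-3-[(4-methoxybenzyl)oxy]-6,10-dimethylundeca-5,9-dien-2-one F4. Horner–Wadsworth–Emmons olefination ((EtO)2P(O)CH2CO2Et, NaH, THF, 0 °C; E/Z to be checked and separated) gives ethyl (2E,4S,6E)-4-[(4-methoxybenzyl)oxy]-3,7,11-trimethyldodeca-2,6,10-trienoate F5. DDQ (CH2Cl2/pH 7 buffer) removes the 4-methoxybenzyl group and gives 6.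

Step 14 (angeloylation of the hindered C3 alcohol). The risks are slow acylation next to the quaternary oxirane carbon, Z-to-E isomerisation to the tiglate, and thermal or acid damage to the epoxy-alkene. The fallback sets out from 19 and comes back at 20. Carbodiimide esterification of 19 with 2-[bis(2,2,2-trifluoroethoxy)phosphoryl]propanoic acid (DCC, DMAP, CH2Cl2, 0 °C) gives (1(10)E,3S,4R,5R,6S,7S)-6-acetoxy-4,5-epoxygermacr-1(10)-en-3-yl 2-[bis(2,2,2-trifluoroethoxy)phosphoryl]propanoate F6. A Still–Gennari olefination (KN(SiMe3)2, 18-crown-6, THF, −78 °C; acetaldehyde) then builds the Z-2-methylbut-2-enoate on the molecule and gives 20.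

**Further compounds**
F1 | step 1 | (R)-4-benzyl-3-{[(4-methoxybenzyl)oxy]acetyl}oxazolidin-2-one | COc1ccc(COCC(=O)N2[C@H](Cc3ccccc3)COC2=O)cc1
F2 | step 1 | (R)-4-benzyl-3-[(2S,4E)-2-[(4-methoxybenzyl)oxy]-5,9-dimethyldeca-4,8-dienoyl]oxazolidin-2-one | COc1ccc(CO[C@H](C(=O)N2[C@H](Cc3ccccc3)COC2=O)C/C=C(\C)CCC=C(C)C)cc1
F3 | step 1 | (2S,4E)-N-methoxy-2-[(4-methoxybenzyl)oxy]-N,5,9-trimethyldeca-4,8-dienamide | COc1ccc(CO[C@H](C(=O)N(C)OC)C/C=C(\C)CCC=C(C)C)cc1
F4 | step 1 | (3S,5E)-3-[(4-methoxybenzyl)oxy]-6,10-dimethylundeca-5,9-dien-2-one | COc1ccc(CO[C@H](C(C)=O)C/C=C(\C)CCC=C(C)C)cc1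
F5 | step 1 | ethyl (2E,4S,6E)-4-[(4-methoxybenzyl)oxy]-3,7,11-trimethyldodeca-2,6,10-trienoate | COc1ccc(CO[C@H](/C(C)=C/C(=O)OCC)C/C=C(\C)CCC=C(C)C)cc1
F6 | step 14 | (1(10)E,3S,4R,5R,6S,7S)-6-acetoxy-4,5-epoxygermacr-1(10)-en-3-yl 2-[bis(2,2,2-trifluoroethoxy)phosphoryl]propanoate | CC(C(=O)O[C@H]1C/C=C(\C)CC[C@@H](C(C)C)[C@H](OC(C)=O)[C@H]2O[C@]12C)P(=O)(OCC(F)(F)F)OCC(F)(F)F
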